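**Retrosynthetic overview**

- Naming used here: unit 1 is the 4-aryl-flavan-3-ol half (rings A, B, C; 2S,3R,4R; 2,3-trans-3,4-cis); unit 2 is the flavan-3,4-diol half (rings D, E, F; 2R,3R,4R; all-cis). Ring D carries unit 1 at C6.
- Last disconnections: global O-debenzylation, then ring F by a chelate-controlled Friedel–Crafts hydroxyalkylation (C4–C4a of unit 2) of an α-benzyloxy aldehyde whose C2 and C3 come from one Jacobsen–Katsuki epoxidation.
- Unit 1: the C3 hydroxyl and C4 hydrogen are put on a 4-aryl-2H-chromene by dihydroxylation anti to the C2 aryl group, then a pinacol hydride shift and borohydride reduction, all relayed from C2.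
- Key disconnection: the C4–C4a bond of ring C, made by 6-endo-dig gold-catalysed hydroarylation of an aryl propargyl ether. The enabling feature is that C4 of unit 1 is a doubly benzylic carbon between C4a of ring A (the only free position ortho to O1, and para to the C7 oxygen) and C6 of ring D (para to the ring F ether oxygen, ortho to the C7 oxygen); at the alkyne oxidation level it is therefore the cation-stabilised alkyne terminus.
- The alkyne comes from a Sonogashira coupling, its single stereocentre (C2 of unit 1) from a copper-catalysed asymmetric propargylic etherification, and both pyrogallol rings from one phenol. Ring order: C (step 11), then F (step 15).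

Key step: step 11

Remark on the chemistry: the sense of induction of the copper/pybox catalyst with this phenol is assumed, and the ligand enantiomer is the one that delivers (R)-12; (S,S)-(salen)MnCl is assumed to give the (2S,3S)-glycidate, as it does for cis-cinnamate esters.

**Route**

Step 1
Reactants: 1 2,3-bis(benzyloxy)benzaldehyde
Product: 3 2,3-bis(benzyloxy)phenol, via aryl formate 2 (not isolated)
Conditions: mCPBA, CH2Cl2, rt; then K2CO3 (cat.), MeOH
Reagents that add atoms: mCPBA OOC(=O)c1cccc(Cl)c1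
Why: Dakin-type Baeyer–Villiger oxidation, in which the electron-rich aryl group migrates in preference to hydride and the formate is then cleaved by methanolysis.

Step 2
Reactants: 3 2,3-bis(benzyloxy)phenol
Product: 4 2,3-bis(benzyloxy)-4-iodophenol
Conditions: NIS (1.0 equiv), TsOH·H2O (10 mol %), MeCN, −20 °C
Reagents that add atoms: N-iodosuccinimide O=C1CCC(=O)N1I
Why: Electrophilic aromatic iodination, expected para to the free hydroxyl (the position also ortho to the C3 benzyloxy group), with one equivalent of reagent and low temperature to limit ortho and double iodination.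

Step 3
Reactants: 5 4-(benzyloxy)benzaldehyde
Product: 6 ethyl (Z)-3-[4-(benzyloxy)phenyl]prop-2-enoate
Conditions: (PhO)2P(O)CH2CO2Et, NaH, THF, −78 to 0 °C
Reagents that add atoms: ethyl 2-(diphenoxyphosphoryl)acetate CCOC(=O)CP(=O)(Oc1ccccc1)Oc1ccccc1
Why: Ando variant of the Horner–Wadsworth–Emmons reaction, in which the diaryl phosphonate makes elimination fast and should give the kinetic Z-enoate from an aromatic aldehyde.

Step 4
Reactants: 6 ethyl (Z)-3-[4-(benzyloxy)phenyl]prop-2-enoate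
Product: 7 ethyl (2S,3S)-3-[4-(benzyloxy)phenyl]oxirane-2-carboxylate
Conditions: (S,S)-(salen)MnCl [(S,S)-N,N'-bis(3,5-di-tert-butylsalicylidene)-1,2-cyclohexanediaminomanganese chloride, C36H52ClMnN2O2] (5 mol %), 4-phenylpyridine N-oxide (0.25 equiv), NaOCl (aq, pH 11.3), CH2Cl2, 0 °C
Reagents that add atoms: sodium hypochlorite [Na+].[O-]Cl
Why: Jacobsen–Katsuki epoxidation of a cis-disubstituted aryl-conjugated alkene, the best substrate class for this catalyst; the catalyst enantiomer sets both stereocentres (the future C3 and C2 of unit 2) as the cis-epoxide.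

Step 5
Reactants: 7 ethyl (2S,3S)-3-[4-(benzyloxy)phenyl]oxirane-2-carboxylate; 4 2,3-bis(benzyloxy)-4-iodophenol
Product: 8 ethyl (2S,3R)-3-[2,3-bis(benzyloxy)-4-iodophenoxy]-3-[4-(benzyloxy)phenyl]-2-hydroxypropanoate
Conditions: Cs2CO3 (0.2 equiv), DMF, 50 °C
Reagents that add atoms: none
Why: Base-catalysed SN2 opening of the glycidate by the phenoxide at the benzylic carbon with inversion, which turns the cis-epoxide into the (2S,3R) arrangement that becomes 2,3-cis in ring F.

Step 6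
Reactants: 8 ethyl (2S,3R)-3-[2,3-bis(benzyloxy)-4-iodophenoxy]-3-[4-(benzyloxy)phenyl]-2-hydroxypropanoate
Product: 9 ethyl (2S,3R)-2-(benzyloxy)-3-[2,3-bis(benzyloxy)-4-iodophenoxy]-3-[4-(benzyloxy)phenyl]propanoate
Conditions: Ag2O (2 equiv), BnBr (3 equiv), CH2Cl2, 4 Å MS, rt, dark
Reagents that add atoms: benzyl bromide BrCc1ccccc1
Why: Williamson-type O-benzylation under neutral silver oxide conditions, which avoids enolisation and β-elimination of the β-aryloxy ester and installs the ether that later acts as the chelating group.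

Step 7
Reactants: 5 4-(benzyloxy)benzaldehyde
Product: 10 rac-1-[4-(benzyloxy)phenyl]prop-2-yn-1-ol
Conditions: HC≡CMgBr, THF, 0 °C; aq NH4Cl
Reagents that add atoms: ethynylmagnesium bromide C#C[Mg]Br
Why: Grignard 1,2-addition to the aldehyde; the alcohol is made racemic because its stereocentre is erased and reset in step 9.

Step 8
Reactants: 10 rac-1-[4-(benzyloxy)phenyl]prop-2-yn-1-ol
Product: 11 rac-1-[4-(benzyloxy)phenyl]prop-2-yn-1-yl acetate
Conditions: Ac2O, Et3N, DMAP (cat.), CH2Cl2, 0 °C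
Reagents that add atoms: acetic anhydride CC(=O)OC(C)=O
Why: DMAP-catalysed acylation that installs the propargylic leaving group.

Step 9
Reactants: 11 rac-1-[4-(benzyloxy)phenyl]prop-2-yn-1-yl acetate; 3 2,3-bis(benzyloxy)phenol
Product: 12 1,2-bis(benzyloxy)-3-{[(1R)-1-[4-(benzyloxy)phenyl]prop-2-yn-1-yl]oxy}benzene
Conditions: CuOTf·0.5C6H6 (5 mol %), Ph-pybox [2,6-bis(4-phenyl-4,5-dihydrooxazol-2-yl)pyridine, enantiomer leading to (R)-12] (10 mol %), i-Pr2NEt (1.2 equiv), toluene, −20 °C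
Reagents that add atoms: none
Why: Copper-catalysed enantioselective propargylic substitution: the copper acetylide loses acetate to a copper allenylidene, so both enantiomers of 11 converge, and the phenoxide oxygen attacks the γ-carbon inside the chiral pybox pocket, which sets C2 of unit 1.

Step 10
Reactants: 12 1,2-bis(benzyloxy)-3-{[(1R)-1-[4-(benzyloxy)phenyl]prop-2-yn-1-yl]oxy}benzene; 9 ethyl (2S,3R)-2-(benzyloxy)-3-[2,3-bis(benzyloxy)-4-iodophenoxy]-3-[4-(benzyloxy)phenyl]propanoate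
Product: 13 ethyl (2S,3R)-2-(benzyloxy)-3-[4-(benzyloxy)phenyl]-3-[2,3-bis(benzyloxy)-4-{(3S)-3-[2,3-bis(benzyloxy)phenoxy]-3-[4-(benzyloxy)phenyl]prop-1-yn-1-yl}phenoxy]propanoate
Conditions: PdCl2(PPh3)2 (3 mol %), CuI (5 mol %), Et3N, THF, 40 °C
Reagents that add atoms: none
Why: Sonogashira coupling of the terminal alkyne with the aryl iodide, which makes the future C4–C6 bond between the units; the ester, benzyl ethers and stereogenic C–O centres are inert to these conditions (the propargylic descriptor changes from R to S by ranking only).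

Step 11
Reactants: 13 ethyl (2S,3R)-2-(benzyloxy)-3-[4-(benzyloxy)phenyl]-3-[2,3-bis(benzyloxy)-4-{(3S)-3-[2,3-bis(benzyloxy)phenoxy]-3-[4-(benzyloxy)phenyl]prop-1-yn-1-yl}phenoxy]propanoate
Product: 14 ethyl (2S,3R)-2-(benzyloxy)-3-[4-(benzyloxy)phenyl]-3-[2,3-bis(benzyloxy)-4-{(2R)-7,8-bis(benzyloxy)-2-[4-(benzyloxy)phenyl]-2H-chromen-4-yl}phenoxy]propanoate
Conditions: Ph3PAuNTf2 (5 mol %), CH2Cl2, 0 °C to rt
Reagents that add atoms: none
Why: Cationic monovalent gold (Ph3PAu+) binds the alkyne and slips towards C3, so that positive charge builds at C4, where ring D stabilises it (ether oxygen para and benzyloxy group ortho to the attachment carbon C6) and the inductively withdrawing propargylic oxygen next to C3 does not oppose it; C4a of ring A then attacks C4 anti to gold, and rearomatisation followed by protodeauration of the vinylgold species releases the 2H-chromene. The closest known reaction type is the gold-catalysed intramolecular hydroarylation of aryl propargyl ethers to 2H-chromenes (a Friedel–Crafts alkenylation). Ring C closes in the 6-endo-dig mode. No stereocentre is formed; the C2 stereocentre lies outside the reacting π system and its C–O bond is not broken, so its configuration should be carried into 14 (descriptor R by ranking only), and the new C3=C4 alkene is the handle through which C2 dictates C3 and C4 in steps 12 and 13. The step needs 6-endo attack at C4 in preference to 5-exo attack at C3 and to attack by the ortho benzyloxy oxygen of ring D, which can reach only C3; both alternatives put the nucleophile on the alkyne carbon that carries no positive charge, and the polarisation by ring D together with the single free ortho position on ring A should secure the regiochemistry. In one operation the acyclic alkyne with one stereocentre in the reacting half becomes the complete 4-arylflavene core of unit 1, with the C4–C4a bond and the C4–C6 link to ring D both in place.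

Step 12
Reactants: 14 ethyl (2S,3R)-2-(benzyloxy)-3-[4-(benzyloxy)phenyl]-3-[2,3-bis(benzyloxy)-4-{(2R)-7,8-bis(benzyloxy)-2-[4-(benzyloxy)phenyl]-2H-chromen-4-yl}phenoxy]propanoate
Product: 15 ethyl (2S,3R)-2-(benzyloxy)-3-[4-(benzyloxy)phenyl]-3-[2,3-bis(benzyloxy)-4-{(2S,3S,4R)-7,8-bis(benzyloxy)-2-[4-(benzyloxy)phenyl]-3,4-dihydroxychroman-4-yl}phenoxy]propanoate
Conditions: OsO4 (5 mol %), NMO (2 equiv), acetone/H2O (4:1), rt
Reagents that add atoms: N-methylmorpholine N-oxide C[N+]1([O-])CCOCC1; water O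
Why: Catalytic OsO4 syn-dihydroxylation of the C3=C4 alkene from the face opposite the C2 aryl group (substrate control, as for flav-3-enes), which places the C3 hydroxyl trans to the C2 aryl group.

Step 13
Reactants: 15 ethyl (2S,3R)-2-(benzyloxy)-3-[4-(benzyloxy)phenyl]-3-[2,3-bis(benzyloxy)-4-{(2S,3S,4R)-7,8-bis(benzyloxy)-2-[4-(benzyloxy)phenyl]-3,4-dihydroxychroman-4-yl}phenoxy]propanoate
Product: 17 ethyl (2S,3R)-2-(benzyloxy)-3-[4-(benzyloxy)phenyl]-3-[2,3-bis(benzyloxy)-4-{(2S,3R,4R)-7,8-bis(benzyloxy)-2-[4-(benzyloxy)phenyl]-3-hydroxychroman-4-yl}phenoxy]propanoate, via flavan-3-one 16 (not isolated)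
Conditions: BF3·OEt2 (0.3 equiv), CH2Cl2, −40 °C; then Et3N, MeOH, NaBH4, −78 °C
Reagents that add atoms: none
Why: Pinacol rearrangement followed by hydride reduction: ionisation of the tertiary, doubly benzylic C4 hydroxyl and suprafacial 1,2-shift of the C3 hydrogen (which sits on the face of the C2 aryl group) should place the C4 aryl group trans to the C2 aryl group in ketone 16, an arrangement also favoured because a quasi-axial C4 aryl group avoids the peri C5–H, and borohydride is then expected to add to C3 from the face opposite that quasi-axial aryl group, giving the C3 hydroxyl cis to the C4 aryl and trans to the C2 aryl group.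

Step 14
Reactants: 17 ethyl (2S,3R)-2-(benzyloxy)-3-[4-(benzyloxy)phenyl]-3-[2,3-bis(benzyloxy)-4-{(2S,3R,4R)-7,8-bis(benzyloxy)-2-[4-(benzyloxy)phenyl]-3-hydroxychroman-4-yl}phenoxy]propanoate
Product: 18 (2S,3R)-2-(benzyloxy)-3-[4-(benzyloxy)phenyl]-3-[2,3-bis(benzyloxy)-4-{(2S,3R,4R)-7,8-bis(benzyloxy)-2-[4-(benzyloxy)phenyl]-3-hydroxychroman-4-yl}phenoxy]propanal
Conditions: i-Bu2AlH (2.2 equiv), CH2Cl2, −78 °C; aq KNaC4H4O6 work-up; used crude
Reagents that add atoms: none
Why: Partial reduction of an α-alkoxy ester by i-Bu2AlH, whose chelated tetrahedral aluminium hemiacetal survives at −78 °C and releases the aldehyde only on work-up (one equivalent is consumed by the free hydroxyl).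

Step 15
Reactants: 18 (2S,3R)-2-(benzyloxy)-3-[4-(benzyloxy)phenyl]-3-[2,3-bis(benzyloxy)-4-{(2S,3R,4R)-7,8-bis(benzyloxy)-2-[4-(benzyloxy)phenyl]-3-hydroxychroman-4-yl}phenoxy]propanal
Product: 19 hepta-O-benzyl ether of 20 [(2R,3R,4R)-3,7,8-tris(benzyloxy)-2-[4-(benzyloxy)phenyl]-6-{7,8-bis(benzyloxy)-2-[4-(benzyloxy)phenyl]-3-hydroxychroman-4-yl}chroman-4-ol; unit 1 arranged as in 20]
Conditions: MgBr2·OEt2 (3 equiv), CH2Cl2, −20 to 0 °C
Reagents that add atoms: none
Why: Intramolecular Friedel–Crafts hydroxyalkylation (6-exo-trig) under Cram chelate control: magnesium bridges the aldehyde and α-benzyloxy oxygens, and C4a of ring D (the only free position ortho to the tethering oxygen, para to the C7 benzyloxy group) can reach the carbonyl carbon only from the side of the C2–C3 bond, which should place the new C4 hydroxyl cis to the C3 benzyloxy group.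

Step 16
Reactants: 19 hepta-O-benzyl ether of 20
Product: 20 (2R,3R,4R)-2-(4-hydroxyphenyl)-6-[(2S,3R,4R)-3,7,8-trihydroxy-2-(4-hydroxyphenyl)chroman-4-yl]chromane-3,4,7,8-tetrol
Conditions: H2 (1 atm), Pd(OH)2/C, EtOAc/MeOH (1:1), rt, stopped at full debenzylation
Reagents that add atoms: none
Why: Hydrogenolysis of the six aryl benzyl ethers and the one secondary benzyl ether under neutral conditions, which should leave the flavan C2–O bonds and, with a short reaction time, the C4 hydroxyl of unit 2 intact.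

**Compound list**

1 | 2,3-bis(benzyloxy)benzaldehyde | O=Cc1cccc(OCc2ccccc2)c1OCc1ccccc1 | starting material
2 | 2,3-bis(benzyloxy)phenyl formate | O=COc1cccc(OCc2ccccc2)c1OCc1ccccc1 | intermediate
3 | 2,3-bis(benzyloxy)phenol | Oc1cccc(OCc2ccccc2)c1OCc1ccccc1 | intermediate
4 | 2,3-bis(benzyloxy)-4-iodophenol | Oc1ccc(I)c(OCc2ccccc2)c1OCc1ccccc1 | intermediate
5 | 4-(benzyloxy)benzaldehyde | O=Cc1ccc(OCc2ccccc2)cc1 | starting material
6 | ethyl (Z)-3-[4-(benzyloxy)phenyl]prop-2-enoate | CCOC(=O)/C=C\c1ccc(OCc2ccccc2)cc1 | intermediate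
7 | ethyl (2S,3S)-3-[4-(benzyloxy)phenyl]oxirane-2-carboxylate (cis-glycidate) | CCOC(=O)[C@H]1O[C@H]1c1ccc(OCc2ccccc2)cc1 | intermediate
8 | ethyl (2S,3R)-3-[2,3-bis(benzyloxy)-4-iodophenoxy]-3-[4-(benzyloxy)phenyl]-2-hydroxypropanoate | CCOC(=O)[C@@H](O)[C@H](Oc1ccc(I)c(OCc2ccccc2)c1OCc1ccccc1)c1ccc(OCc2ccccc2)cc1 | intermediate
9 | ethyl (2S,3R)-2-(benzyloxy)-3-[2,3-bis(benzyloxy)-4-iodophenoxy]-3-[4-(benzyloxy)phenyl]propanoate | CCOC(=O)[C@@H](OCc1ccccc1)[C@H](Oc1ccc(I)c(OCc2ccccc2)c1OCc1ccccc1)c1ccc(OCc2ccccc2)cc1 | intermediate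
10 | rac-1-[4-(benzyloxy)phenyl]prop-2-yn-1-ol | C#CC(O)c1ccc(OCc2ccccc2)cc1 | intermediate
11 | rac-1-[4-(benzyloxy)phenyl]prop-2-yn-1-yl acetate | C#CC(OC(C)=O)c1ccc(OCc2ccccc2)cc1 | intermediate
12 | 1,2-bis(benzyloxy)-3-{[(1R)-1-[4-(benzyloxy)phenyl]prop-2-yn-1-yl]oxy}benzene | C#C[C@@H](Oc1cccc(OCc2ccccc2)c1OCc1ccccc1)c1ccc(OCc2ccccc2)cc1 | intermediate
13 | diaryl alkyne: ethyl (2S,3R)-2-(benzyloxy)-3-[4-(benzyloxy)phenyl]-3-[2,3-bis(benzyloxy)-4-{(3S)-3-[2,3-bis(benzyloxy)phenoxy]-3-[4-(benzyloxy)phenyl]prop-1-yn-1-yl}phenoxy]propanoate | CCOC(=O)[C@@H](OCc1ccccc1)[C@H](Oc1ccc(C#C[C@@H](Oc2cccc(OCc3ccccc3)c2OCc2ccccc2)c2ccc(OCc3ccccc3)cc2)c(OCc2ccccc2)c1OCc1ccccc1)c1ccc(OCc2ccccc2)cc1 | intermediate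
14 | 4-aryl-2H-chromene: ethyl (2S,3R)-2-(benzyloxy)-3-[4-(benzyloxy)phenyl]-3-[2,3-bis(benzyloxy)-4-{(2R)-7,8-bis(benzyloxy)-2-[4-(benzyloxy)phenyl]-2H-chromen-4-yl}phenoxy]propanoate | CCOC(=O)[C@@H](OCc1ccccc1)[C@H](Oc1ccc(C2=C[C@H](c3ccc(OCc4ccccc4)cc3)Oc3c(OCc4ccccc4)c(OCc4ccccc4)ccc23)c(OCc2ccccc2)c1OCc1ccccc1)c1ccc(OCc2ccccc2)cc1 | intermediate
15 | 3,4-cis-diol (both hydroxyls trans to the C2 aryl group): ethyl (2S,3R)-2-(benzyloxy)-3-[4-(benzyloxy)phenyl]-3-[2,3-bis(benzyloxy)-4-{(2S,3S,4R)-7,8-bis(benzyloxy)-2-[4-(benzyloxy)phenyl]-3,4-dihydroxychroman-4-yl}phenoxy]propanoate | CCOC(=O)[C@@H](OCc1ccccc1)[C@H](Oc1ccc([C@@]2(O)c3ccc(OCc4ccccc4)c(OCc4ccccc4)c3O[C@@H](c3ccc(OCc4ccccc4)cc3)[C@@H]2O)c(OCc2ccccc2)c1OCc1ccccc1)c1ccc(OCc2ccccc2)cc1 | intermediate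
16 | 2,4-trans flavan-3-one: ethyl (2S,3R)-2-(benzyloxy)-3-[4-(benzyloxy)phenyl]-3-[2,3-bis(benzyloxy)-4-{(2S,4R)-7,8-bis(benzyloxy)-2-[4-(benzyloxy)phenyl]-3-oxochroman-4-yl}phenoxy]propanoate | CCOC(=O)[C@@H](OCc1ccccc1)[C@H](Oc1ccc([C@@H]2c3ccc(OCc4ccccc4)c(OCc4ccccc4)c3O[C@@H](c3ccc(OCc4ccccc4)cc3)C2=O)c(OCc2ccccc2)c1OCc1ccccc1)c1ccc(OCc2ccccc2)cc1 | intermediate
17 | 2,3-trans-3,4-cis 4-aryl-flavan-3-ol ester: ethyl (2S,3R)-2-(benzyloxy)-3-[4-(benzyloxy)phenyl]-3-[2,3-bis(benzyloxy)-4-{(2S,3R,4R)-7,8-bis(benzyloxy)-2-[4-(benzyloxy)phenyl]-3-hydroxychroman-4-yl}phenoxy]propanoate | CCOC(=O)[C@@H](OCc1ccccc1)[C@H](Oc1ccc([C@@H]2c3ccc(OCc4ccccc4)c(OCc4ccccc4)c3O[C@@H](c3ccc(OCc4ccccc4)cc3)[C@@H]2O)c(OCc2ccccc2)c1OCc1ccccc1)c1ccc(OCc2ccccc2)cc1 | intermediate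
18 | aldehyde: (2S,3R)-2-(benzyloxy)-3-[4-(benzyloxy)phenyl]-3-[2,3-bis(benzyloxy)-4-{(2S,3R,4R)-7,8-bis(benzyloxy)-2-[4-(benzyloxy)phenyl]-3-hydroxychroman-4-yl}phenoxy]propanal | O=C[C@@H](OCc1ccccc1)[C@H](Oc1ccc([C@@H]2c3ccc(OCc4ccccc4)c(OCc4ccccc4)c3O[C@@H](c3ccc(OCc4ccccc4)cc3)[C@@H]2O)c(OCc2ccccc2)c1OCc1ccccc1)c1ccc(OCc2ccccc2)cc1 | intermediate
19 | hepta-O-benzyl ether of 20 (six phenolic oxygens and the C3 oxygen of unit 2 benzylated; free hydroxyls at C4 of unit 2 and C3 of unit 1; all six stereocentres arranged as in 20) | c1ccccc1COc1ccc([C@H]2Oc3c(cc([C@@H]4c5ccc(OCc6ccccc6)c(OCc6ccccc6)c5O[C@@H](c5ccc(OCc6ccccc6)cc5)[C@@H]4O)c(OCc4ccccc4)c3OCc3ccccc3)[C@@H](O)[C@H]2OCc2ccccc2)cc1 | intermediate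
20 | (2R,3R,4R)-2-(4-hydroxyphenyl)-6-[(2S,3R,4R)-3,7,8-trihydroxy-2-(4-hydroxyphenyl)chroman-4-yl]chromane-3,4,7,8-tetrol | Oc1ccc([C@H]2Oc3c(cc([C@@H]4c5ccc(O)c(O)c5O[C@@H](c5ccc(O)cc5)[C@@H]4O)c(O)c3O)[C@@H](O)[C@H]2O)cc1 | target

**Step count and risks**

Total step count: 16.

Longest linear sequence: 11 steps (5 → 6 → 7 → 8 → 9 → 13 → 14 → 15 → 17 → 18 → 19 → 20; the branch from 1 through 3 and 4 is equally long).

Steps most likely to fail:

Step 13. The C4 configuration of the transient ketone may be lost by enolisation towards the doubly benzylic C4–H, or hydride may be delivered from the wrong face of the carbonyl. The fallback avoids the ketone: it sets out from 15 and returns at 17. The secondary hydroxyl of 15 alone is acetylated (Ac2O, pyridine, DMAP) to give the 3-O-acetate F1. Ionic hydrogenation of F1 (Et3SiH, BF3·OEt2, CH2Cl2, −78 °C) removes the tertiary benzylic hydroxyl; the neighbouring acetoxy group shields its own face of the C4 cation as the bridged acetoxonium ion, so hydride should enter anti to it and give the 3,4-cis acetate F2. Mild ethanolysis (K2CO3, EtOH, 0 °C) then gives 17.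

Step 15. The arene may attack through a non-chelated aldehyde conformer, so that facial selectivity at C4 of unit 2 is poor. The fallback moves control of this centre from the C–C bond formation to a ketone reduction: it sets out from 18 and returns at 19. The ring closure is run without regard to selectivity, so that the 3,4-trans C4 epimer F3 forms beside 19. The mixture is oxidised with MnO2 in CH2Cl2 (the non-benzylic hydroxyl of unit 1 is not touched) to the 2,3-cis flavan-4-one F4. Reduction of F4 with NaBH4 in MeOH/CH2Cl2 at −78 °C should deliver hydride opposite the axial C3 benzyloxy group and give 19.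

Step 16. Once the para C7 oxygen of ring D is unmasked, the benzylic C4–O bond of unit 2 may be hydrogenolysed while the slower secondary benzyl ether is still being cleaved. The fallback creates the C4 hydroxyl last: it sets out from 19 and returns at 20. Compound 19 is oxidised with MnO2 to the flavan-4-one F4, which has no benzylic hydroxyl to lose. Hydrogenolysis of F4 (H2, Pd(OH)2/C, EtOAc/MeOH) gives the free heptahydroxy dihydroflavonol F5. Reduction of F5 with NaBH4 in EtOH at 0 °C under argon, the classical route from dihydroflavonols to flavan-3,4-diols, should add hydride opposite the axial C3 hydroxyl and give the 3,4-cis diol 20.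

Further compounds
F1 | step 13 | 3-O-acetate of diol 15 (unit 1 C3 acetoxy, C4 tertiary hydroxyl free) | CCOC(=O)[C@@H](OCc1ccccc1)[C@H](Oc1ccc([C@@]2(O)c3ccc(OCc4ccccc4)c(OCc4ccccc4)c3O[C@@H](c3ccc(OCc4ccccc4)cc3)[C@@H]2OC(C)=O)c(OCc2ccccc2)c1OCc1ccccc1)c1ccc(OCc2ccccc2)cc1
F2 | step 13 | 3-O-acetate of 17 (2,3-trans-3,4-cis) | CCOC(=O)[C@@H](OCc1ccccc1)[C@H](Oc1ccc([C@@H]2c3ccc(OCc4ccccc4)c(OCc4ccccc4)c3O[C@@H](c3ccc(OCc4ccccc4)cc3)[C@@H]2OC(C)=O)c(OCc2ccccc2)c1OCc1ccccc1)c1ccc(OCc2ccccc2)cc1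
F3 | step 15 | C4 epimer of 19 in unit 2 (2,3-cis-3,4-trans) | c1ccccc1COc1ccc([C@H]2Oc3c(cc([C@@H]4c5ccc(OCc6ccccc6)c(OCc6ccccc6)c5O[C@@H](c5ccc(OCc6ccccc6)cc5)[C@@H]4O)c(OCc4ccccc4)c3OCc3ccccc3)[C@H](O)[C@H]2OCc2ccccc2)cc1
F4 | step 15 | 2,3-cis flavan-4-one from 19 (unit 2 C4 ketone, otherwise as 19) | c1ccccc1COc1ccc([C@H]2Oc3c(cc([C@@H]4c5ccc(OCc6ccccc6)c(OCc6ccccc6)c5O[C@@H](c5ccc(OCc6ccccc6)cc5)[C@@H]4O)c(OCc4ccccc4)c3OCc3ccccc3)C(=O)[C@H]2OCc2ccccc2)cc1
F5 | step 16 | (2R,3S)-3,7,8-trihydroxy-2-(4-hydroxyphenyl)-6-[(2S,3R,4R)-3,7,8-trihydroxy-2-(4-hydroxyphenyl)chroman-4-yl]chroman-4-one | Oc1ccc([C@H]2Oc3c(cc([C@@H]4c5ccc(O)c(O)c5O[C@@H](c5ccc(O)cc5)[C@@H]4O)c(O)c3O)C(=O)[C@H]2O)cc1
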